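**Retrosynthetic overview**

1. Labels: ring A = N4–C3–C2(Me)–C25(=O)–C20; ring B = N4–C5–C6–C22–C21–C20; ring C = C6–C7–C8–C9–C13–C14–C22; ring D = C9–C13 with C12=C13; lactone ring E = C14–C15–C16–C17(=O)–O18–C19; ring F = C14–C19–C20–C21–C22; C23 = CH2OH on C22. The strategy rests on quaternary C14 (common to rings C, E and F, bonded to sp2 C13): it is γ to the lactone carbonyl C17 and bonded to the lactone O–CH carbon C19, so C14–C19 is a vinylogous aldol bond and O18–C17 an acyl transfer onto a Z-ester.
2. Last: conjugate reduction of the ene-lactone and acid deprotection. Before that, rings F and E close together from the tetracyclic A/B/C/D Z-enoate carrying CHO on C20 (key step).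
3. The Z-enoate comes from the C14 aldehyde (Still–Gennari), which comes from a [2,3]-Wittig–Still shift of the C12 allylic alcohol of a ring C/D enone. Ring C closes by aldol condensation of a C14 aldehyde onto a cyclopentanone (ring D, C9) attached by rhodium-catalysed asymmetric conjugate addition to cyclopent-2-enone.
4. C22 is made quaternary by nitrile-anion hydroxymethylation. Ring A closes by N-alkylation after an ester-enolate aldol of the ring B pipecolate with the aldehyde from the Roche ester (C20, C2). Ring B comes from iridium-catalysed allylic alkylation (C6) and a Michael/N-alkylation annulation.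
5. Order of ring formation: B, A, (D attached), C, then F and E in one operation.

Key step: step 25

Remark 1 (assumption): centres that are later planarised or oxidised (C20 and C22 in 4–7, C22 in 13–18, the C25 carbinol in 11–13, C12 in 29–30, C14 in 31–36) are left undefined or drawn as the expected epimer; either epimer should converge.
Remark 2 (assumption): the ligand enantiomers in steps 2 and 16 are the ones expected from the usual facial models and would be confirmed on the first intermediate; compound 1 is bought as the E isomer.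

**Route**

Step 1
Reactants: 1 tert-butyl N-[(2E)-4-hydroxybut-2-en-1-yl]carbamate
Product: 2 (2E)-4-[(tert-butoxycarbonyl)amino]but-2-en-1-yl methyl carbonate
Conditions: ClCO2Me, pyridine, CH2Cl2, 0 °C
Reagents that add atoms: methyl chloroformate, COC(=O)Cl
Why: O-acylation of the primary allylic alcohol (carbonate formation) installs the leaving group for the allylic substitution, and the carbamate N–H should not compete under pyridine.

Step 2
Reactants: 2 (2E)-4-[(tert-butoxycarbonyl)amino]but-2-en-1-yl methyl carbonate; 3 methyl cyanoacetate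
Product: 4 methyl (3S)-3-{[(tert-butoxycarbonyl)amino]methyl}-2-cyanopent-4-enoate (C2 epimers)
Conditions: [Ir(cod)Cl]2 (2 mol %), BINOL-derived bis(1-phenylethyl)phosphoramidite (4 mol %, enantiomer giving 3S), n-PrNH2 (activation), 3 (3 equiv), THF, 25 °C
Reagents that add atoms: none
Why: Iridium-catalysed asymmetric allylic alkylation should deliver the cyanoacetate to the substituted allyl terminus (branched product), the ligand fixing the face and so C6, while the acidic C22 centre stays epimeric and is reset later.

Step 3
Reactants: 4 methyl (3S)-3-{[(tert-butoxycarbonyl)amino]methyl}-2-cyanopent-4-enoate; 5 methyl 2-bromoacrylate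
Product: 7 1-tert-butyl 2,4-dimethyl (5S)-4-cyano-5-ethenylpiperidine-1,2,4-tricarboxylate, via bromo ester 6 (not isolated)
Conditions: Cs2CO3 (2.2 equiv), n-Bu4NI (10 mol %), DMF, 0 → 25 °C
Reagents that add atoms: none
Why: Michael addition of the cyanoacetate carbanion to the bromoacrylate followed by intramolecular N-alkylation of the carbamate anion on the α-bromo ester (6-exo-tet, Michael-initiated ring closure) should close ring B, the C20 and C22 epimers being of no consequence.

Step 4
Reactants: 8 methyl (R)-3-hydroxy-2-methylpropanoate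
Product: 9 methyl (R)-3-[(tert-butyldimethylsilyl)oxy]-2-methylpropanoate
Conditions: t-BuMe2SiCl, imidazole, CH2Cl2, 25 °C
Reagents that add atoms: tert-butyldimethylsilyl chloride, CC(C)(C)[Si](C)(C)Cl
Why: Silylation of the primary alcohol protects C3–O through the aldol without touching the stereocentre C2.

Step 5
Reactants: 9 methyl (R)-3-[(tert-butyldimethylsilyl)oxy]-2-methylpropanoate
Product: 10 (R)-3-[(tert-butyldimethylsilyl)oxy]-2-methylpropanal
Conditions: i-Bu2AlH (1.05 equiv), CH2Cl2, −78 °C; aq. potassium sodium tartrate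
Reagents that add atoms: none
Why: Partial ester reduction stops at the aluminium hemiacetal at −78 °C, and the α-methyl aldehyde is used at once so that C2 should not epimerise.

Step 6
Reactants: 7 1-tert-butyl 2,4-dimethyl (5S)-4-cyano-5-ethenylpiperidine-1,2,4-tricarboxylate; 10 (R)-3-[(tert-butyldimethylsilyl)oxy]-2-methylpropanal
Product: 11 N-Boc piperidine aldol adduct (C20 quaternary, its methyl ester cis to the C6 vinyl group; C25 carbinol; C3–OTBS)
Conditions: LiN(SiMe3)2 (1.1 equiv), THF, −78 °C; then 10, −78 °C; AcOH, −78 °C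
Reagents that add atoms: none
Why: Lithium ester-enolate aldol addition in which only C20–H is acidic enough (C22 is quaternary) and the aldehyde should approach the exocyclic enolate anti to the pseudoaxial C22 substituent with the vinyl group pseudoequatorial, so the new C20–C25 bond ends trans and the ester (C19) cis to the vinyl group; the C25 carbinol (Felkin–Anh epimer drawn) is oxidised in step 8.

Step 7
Reactants: 11 N-Boc piperidine aldol adduct
Product: 13 indolizidine carbinol (rings A and B; C25–OH; C19 methyl ester; cyano ester on C22; vinyl on C6), via amino diol 12 (not isolated)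
Conditions: CF3CO2H/CH2Cl2/H2O, 0 → 25 °C; evaporate; then PPh3, CBr4, Et3N, CH2Cl2, 0 → 25 °C
Reagents that add atoms: none
Why: Acid removes the carbamate and the primary silyl ether, and Appel activation of the primary C3–OH followed by 5-exo-tet N-alkylation should close ring A while the hindered secondary C25–OH is left alone.

Step 8
Reactants: 13 indolizidine carbinol
Product: 14 indolizidinone (C25 ketone)
Conditions: Dess–Martin periodinane, NaHCO3, CH2Cl2, 0 → 25 °C
Reagents that add atoms: none
Why: Dess–Martin oxidation under buffered neutral conditions gives the ketone, which cannot enolise toward quaternary C20 and should keep C2.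

Step 9
Reactants: 14 indolizidinone
Product: 15 C25 ethylene ketal (1,3-dioxolane)
Conditions: Me3SiOCH2CH2OSiMe3, Me3SiOTf (1.6 equiv), CH2Cl2, −20 → 20 °C
Reagents that add atoms: 1,2-bis(trimethylsilyloxy)ethane, C[Si](C)(C)OCCO[Si](C)(C)C
Why: Silyl-triflate-mediated ketalisation (Noyori conditions) is aprotic and cold, so the five-ring ketone should be masked without enolisation toward C2, the extra triflate covering the basic nitrogen.

Step 10
Reactants: 15 C25 ethylene ketal
Product: 16 ketal nitrile (C22–H, epimers)
Conditions: LiCl, H2O, DMSO, 130 °C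
Reagents that add atoms: none
Why: Krapcho dealkoxycarbonylation removes only the activated α-cyano ester on C22, the unactivated ester on quaternary C20 and the ketal being inert to chloride.

Step 11
Reactants: 16 ketal nitrile
Product: 17 primary alcohol (C19 hydroxymethyl on C20)
Conditions: LiBH4, THF/MeOH, 0 → 45 °C
Reagents that add atoms: none
Why: LiBH4 reduces the ester to the alcohol and should leave the nitrile and the ketal untouched (chemoselective ester reduction).

Step 12
Reactants: 17 primary alcohol
Product: 18 C19 triethylsilyl ether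
Conditions: Et3SiCl, imidazole, CH2Cl2, 0 °C
Reagents that add atoms: chlorotriethylsilane, CC[Si](Cl)(CC)CC
Why: Silylation gives a group that can later be removed in the presence of the tert-butyldimethylsilyl ether.

Step 13
Reactants: 18 C19 triethylsilyl ether
Product: 20 quaternary nitrile with CH2OSi(t-Bu)Me2 on C22 (nitrile cis to the C6 vinyl and C19 groups), via hydroxymethyl nitrile 19 (not isolated)
Conditions: LiN(i-Pr)2, THF, −78 °C; CH2O (g), −78 → −40 °C; then t-BuMe2SiCl, imidazole, DMF, 0 → 25 °C
Reagents that add atoms: formaldehyde, C=O; tert-butyldimethylsilyl chloride, CC(C)(C)[Si](C)(C)Cl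
Why: Nitrile-anion hydroxymethylation in which formaldehyde should add to the planar metalated nitrile from the equatorial side, anti to the axial CH2OSiEt3 group on C20 and trans to the C6 vinyl group, which sets C22 with the nitrile axial, and the alkoxide is silylated in the flask.

Step 14
Reactants: 20 quaternary nitrile
Product: 21 C14 aldehyde (CHO on C22)
Conditions: i-Bu2AlH, toluene, −78 → −20 °C; then aq. potassium sodium tartrate, SiO2
Reagents that add atoms: water, O
Why: Single hydride addition to the nitrile gives an aluminium aldimine that hydrolyses to the aldehyde, with the silyl ethers and the ketal surviving.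

Step 15
Reactants: 21 C14 aldehyde; 22 4,4,5,5-tetramethyl-2-vinyl-1,3,2-dioxaborolane
Product: 23 (E)-alkenylboronate (C7=C8–B on C6)
Conditions: second-generation Grubbs catalyst (H2IMes)(PCy3)Cl2Ru=CHPh (10 mol %), 22 (4 equiv), CH2Cl2, 40 °C
Reagents that add atoms: none
Why: Olefin cross-metathesis of the only alkene of 21 with the vinylboronate should give the E-alkenylboronate with loss of ethene.

Step 16
Reactants: 23 (E)-alkenylboronate; 24 cyclopent-2-en-1-one
Product: 25 (E)-alkenyl cyclopentanone (C9 S, ketone at C12)
Conditions: [Rh(cod)Cl]2 (3 mol %), (S)-BINAP (7 mol %), K3PO4, 24 (3 equiv), dioxane/H2O 10:1, 40 °C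
Reagents that add atoms: none
Why: Hayashi–Miyaura asymmetric conjugate addition attaches ring D, and the rhodium–(S)-BINAP complex should set C9 by catalyst control, independent of the distant centres, while the hindered neopentyl aldehyde is not attacked.

Step 17
Reactants: 25 (E)-alkenyl cyclopentanone
Product: 26 keto aldehyde (saturated C7–C8 link)
Conditions: H2 (1 atm), Pd/C, EtOAc, 25 °C
Reagents that add atoms: none
Why: Heterogeneous hydrogenation saturates the disubstituted alkene, the only C=C present, without reducing the ketone or the aldehyde.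

Step 18
Reactants: 26 keto aldehyde
Product: 28 tetracyclic enone (C12 ketone, C13=C14), via aldol adduct 27 (not isolated)
Conditions: piperidine, AcOH, toluene, 80 °C
Reagents that add atoms: none
Why: Intramolecular aldol condensation (7-(enolexo)-exo-trig, amine-promoted Mannich–elimination variant) should close ring C because the aldehyde has no α-hydrogen and only C13 of the ketone can reach it in a seven-membered ring, dehydration giving the conjugated enone.

Step 19
Reactants: 28 tetracyclic enone
Product: 29 allylic alcohol (C12–OH, C13=C14)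
Conditions: NaBH4, CeCl3·7H2O, MeOH, −40 °C
Reagents that add atoms: none
Why: Luche reduction gives 1,2-reduction of the enone; the configuration of the new C12 carbinol is lost again in step 21.

Step 20
Reactants: 29 allylic alcohol
Product: 30 tributylstannylmethyl ether
Conditions: KH, Bu3SnCH2I, 18-crown-6, THF, 0 → 25 °C
Reagents that add atoms: tributyl(iodomethyl)stannane, CCCC[Sn](CI)(CCCC)CCCC
Why: Williamson etherification of the potassium alkoxide installs the tin handle for the rearrangement.

Step 21
Reactants: 30 tributylstannylmethyl ether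
Product: 31 homoallylic alcohol (C14–CH2OH, C12=C13)
Conditions: n-BuLi, THF, −78 → −30 °C
Reagents that add atoms: none
Why: Tin–lithium exchange and [2,3]-Wittig–Still rearrangement should deliver the CH2O carbon (C15) suprafacially to C14 and move the double bond to C12=C13, the C14 configuration following from C12 and being erased in step 25.

Step 22
Reactants: 31 homoallylic alcohol; 32 methyl bis(2,2,2-trifluoroethoxy)phosphinylacetate
Product: 34 Z-enoate with C19 triethylsilyl ether, via aldehyde 33 (not isolated)
Conditions: Dess–Martin periodinane, NaHCO3, CH2Cl2, 0 °C; filter; then 32, KN(SiMe3)2, 18-crown-6, THF, −78 °C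
Reagents that add atoms: none
Why: Buffered oxidation gives the β,γ-unsaturated aldehyde, which is taken crude into the Still–Gennari olefination so that it should not move into conjugation, the electron-poor phosphonate with dissociated potassium giving the Z-enoate.

Step 23
Reactants: 34 Z-enoate with C19 triethylsilyl ether
Product: 35 Z-enoate primary alcohol (C19–OH)
Conditions: HF·pyridine, pyridine, THF, 0 °C
Reagents that add atoms: none
Why: Buffered fluoride should cleave the triethylsilyl ether selectively and leave the tert-butyldimethylsilyl ether, the ketal and the Z-enoate.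

Step 24
Reactants: 35 Z-enoate primary alcohol
Product: 36 tetracyclic Z-enoate with formyl group on C20 (ketal, tert-butyldimethylsilyl ether)
Conditions: Dess–Martin periodinane, NaHCO3, CH2Cl2, 0 → 25 °C
Reagents that add atoms: none
Why: Dess–Martin oxidation gives the non-enolisable α-amino aldehyde under conditions that should not touch the acidic C14–H.

Step 25
Reactants: 36 tetracyclic Z-enoate with formyl group on C20
Product: 38 hexacyclic α,β-unsaturated lactone (ketal, tert-butyldimethylsilyl ether), via hydroxy ester 37 (not isolated)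
Conditions: KN(SiMe3)2 (1.2 equiv), THF, −78 → −20 °C; aq. NH4Cl
Reagents that add atoms: none
Why: KN(SiMe3)2 removes C14–H, the only proton allylic to both the enoate and C12=C13 (the C20 aldehyde has no α-hydrogen and the ketal blocks C25), the extended enolate adds through C14 to the C19 aldehyde, and the C19 alkoxide then acylates on the Z-ester C17 with loss of methoxide; the closest known reaction type is the intramolecular vinylogous aldol addition of an ester dienolate with lactonisation to a 5,6-dihydropyran-2-one. Ring F closes 5-exo-trig at the aldehyde carbon (C14–C19) and ring E closes 6-exo-trig at the ester carbonyl (O18–C17). C14 is set by the three-atom link C22–C21–C20, which lets the aldehyde reach only the face of planar C14 that is cis to C21, and C19 is set because only the alkoxide cis to the enoate arm can lactonise while the aldol is reversible, so the other epimer should return. The step needs γ-attack rather than attack through C16 or C12, and this is secured by ring size: γ-attack gives a five-membered ring, the alternatives would need bridged seven-membered rings. The Z geometry of C15=C16 should be kept in the enolate at low temperature, which holds the ester within reach of the alkoxide.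

Step 26
Reactants: 38 hexacyclic α,β-unsaturated lactone
Product: 39 saturated lactone (ketal, tert-butyldimethylsilyl ether)
Conditions: [(Ph3P)CuH]6 (0.5 equiv), H2O (5 equiv), benzene, 25 °C
Reagents that add atoms: none
Why: Copper hydride conjugate reduction adds hydride to C15 and water protonates the enolate, the isolated trisubstituted C12=C13 bond and the lactone carbonyl being inert.

Step 27
Reactants: 39 saturated lactone
Product: 40 target CNP0180795.1
Conditions: 3 M aq. HCl, THF, 40 °C; NaHCO3
Reagents that add atoms: water, O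
Why: Acid hydrolysis removes the dioxolane and the silyl ether in one operation, the lactone and the non-eliminable β-acyloxy ketone are stable to it, and mild conditions should limit epimerisation of C2.

**Compound list**

1 | tert-butyl N-[(2E)-4-hydroxybut-2-en-1-yl]carbamate | CC(C)(C)OC(=O)NC/C=C/CO | starting material
2 | (2E)-4-[(tert-butoxycarbonyl)amino]but-2-en-1-yl methyl carbonate | CC(C)(C)OC(=O)NC/C=C/COC(=O)OC | intermediate
3 | methyl cyanoacetate | N#CCC(=O)OC | starting material
4 | methyl (3S)-3-{[(tert-butoxycarbonyl)amino]methyl}-2-cyanopent-4-enoate (C2 epimers) | CC(C)(C)OC(=O)NC[C@@H](C=C)C(C#N)C(=O)OC | intermediate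
5 | methyl 2-bromoacrylate | C=C(Br)C(=O)OC | starting material
6 | dimethyl 2-bromo-4-{(2S)-1-[(tert-butoxycarbonyl)amino]but-3-en-2-yl}-4-cyanopentanedioate (epimers at C2 and C4) | CC(C)(C)OC(=O)NC[C@@H](C=C)C(C#N)(C(=O)OC)CC(Br)C(=O)OC | intermediate
7 | 1-tert-butyl 2,4-dimethyl (5S)-4-cyano-5-ethenylpiperidine-1,2,4-tricarboxylate (ring B; epimers at C2 and C4) | CC(C)(C)OC(=O)N1C[C@@H](C=C)C(C#N)(C(=O)OC)CC1C(=O)OC | intermediate
8 | methyl (R)-3-hydroxy-2-methylpropanoate | C[C@@H](C(=O)OC)CO | starting material
9 | methyl (R)-3-[(tert-butyldimethylsilyl)oxy]-2-methylpropanoate | C[C@@H](C(=O)OC)CO[Si](C)(C)C(C)(C)C | intermediate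
10 | (R)-3-[(tert-butyldimethylsilyl)oxy]-2-methylpropanal | C[C@@H](C=O)CO[Si](C)(C)C(C)(C)C | intermediate
11 | N-Boc piperidine aldol adduct (C20 ester cis to vinyl; C25 carbinol; C22 epimers) | CC(C)(C)OC(=O)N1C[C@@H](C=C)C(C#N)(C(=O)OC)C[C@]1(C(=O)OC)[C@@H](O)[C@H](C)CO[Si](C)(C)C(C)(C)C | intermediate
12 | amino diol (11 without carbamate and silyl group) | N1C[C@@H](C=C)C(C#N)(C(=O)OC)C[C@]1(C(=O)OC)[C@@H](O)[C@H](C)CO | intermediate
13 | indolizidine carbinol (rings A and B, C25–OH) | C[C@@H]1CN2C[C@@H](C=C)C(C#N)(C(=O)OC)C[C@]2(C(=O)OC)[C@H]1O | intermediate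
14 | indolizidinone (C25 ketone) | C[C@@H]1CN2C[C@@H](C=C)C(C#N)(C(=O)OC)C[C@]2(C(=O)OC)C1=O | intermediate
15 | C25 ethylene ketal of 14 | C[C@@H]1CN2C[C@@H](C=C)C(C#N)(C(=O)OC)C[C@]2(C(=O)OC)C13OCCO3 | intermediate
16 | ketal nitrile (C22–H, epimers; C19 methyl ester) | C[C@@H]1CN2C[C@@H](C=C)C(C#N)C[C@]2(C(=O)OC)C13OCCO3 | intermediate
17 | ketal nitrile primary alcohol (C19–OH) | C[C@@H]1CN2C[C@@H](C=C)C(C#N)C[C@]2(CO)C13OCCO3 | intermediate
18 | C19 triethylsilyl ether of 17 | C[C@@H]1CN2C[C@@H](C=C)C(C#N)C[C@]2(CO[Si](CC)(CC)CC)C13OCCO3 | intermediate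
19 | C22 hydroxymethyl nitrile | C[C@@H]1CN2C[C@@H](C=C)[C@](C#N)(CO)C[C@]2(CO[Si](CC)(CC)CC)C13OCCO3 | intermediate
20 | C22 quaternary nitrile with CH2OSi(t-Bu)Me2 | C[C@@H]1CN2C[C@@H](C=C)[C@](C#N)(CO[Si](C)(C)C(C)(C)C)C[C@]2(CO[Si](CC)(CC)CC)C13OCCO3 | intermediate
21 | C14 aldehyde | C[C@@H]1CN2C[C@@H](C=C)[C@](C=O)(CO[Si](C)(C)C(C)(C)C)C[C@]2(CO[Si](CC)(CC)CC)C13OCCO3 | intermediate
22 | 4,4,5,5-tetramethyl-2-vinyl-1,3,2-dioxaborolane | C=CB1OC(C)(C)C(C)(C)O1 | starting material
23 | (E)-alkenylboronate | C[C@@H]1CN2C[C@@H](/C=C/B3OC(C)(C)C(C)(C)O3)[C@](C=O)(CO[Si](C)(C)C(C)(C)C)C[C@]2(CO[Si](CC)(CC)CC)C14OCCO4 | intermediate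
24 | cyclopent-2-en-1-one | O=C1C=CCC1 | starting material
25 | (E)-alkenyl cyclopentanone (C9 S) | C[C@@H]1CN2C[C@@H](/C=C/[C@H]3CCC(=O)C3)[C@](C=O)(CO[Si](C)(C)C(C)(C)C)C[C@]2(CO[Si](CC)(CC)CC)C14OCCO4 | intermediate
26 | keto aldehyde | C[C@@H]1CN2C[C@@H](CC[C@H]3CCC(=O)C3)[C@](C=O)(CO[Si](C)(C)C(C)(C)C)C[C@]2(CO[Si](CC)(CC)CC)C14OCCO4 | intermediate
27 | β-hydroxy ketone (aldol adduct, C13 and C14 undefined) | C[C@@H]1CN2C[C@H]3CC[C@H]4CCC(=O)C4C(O)[C@@]3(CO[Si](C)(C)C(C)(C)C)C[C@]2(CO[Si](CC)(CC)CC)C15OCCO5 | intermediate
28 | tetracyclic enone (C12=O, C13=C14) | C[C@@H]1CN2C[C@H]3CC[C@H]4CCC(=O)C4=C[C@@]3(CO[Si](C)(C)C(C)(C)C)C[C@]2(CO[Si](CC)(CC)CC)C15OCCO5 | intermediate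
29 | allylic alcohol (C12–OH) | C[C@@H]1CN2C[C@H]3CC[C@H]4CC[C@@H](O)C4=C[C@@]3(CO[Si](C)(C)C(C)(C)C)C[C@]2(CO[Si](CC)(CC)CC)C15OCCO5 | intermediate
30 | tributylstannylmethyl ether | C[C@@H]1CN2C[C@H]3CC[C@H]4CC[C@@H](OC[Sn](CCCC)(CCCC)CCCC)C4=C[C@@]3(CO[Si](C)(C)C(C)(C)C)C[C@]2(CO[Si](CC)(CC)CC)C15OCCO5 | intermediate
31 | homoallylic alcohol (C14–CH2OH, C12=C13) | C[C@@H]1CN2C[C@H]3CC[C@H]4CCC=C4[C@@H](CO)[C@@]3(CO[Si](C)(C)C(C)(C)C)C[C@]2(CO[Si](CC)(CC)CC)C15OCCO5 | intermediate
32 | methyl bis(2,2,2-trifluoroethoxy)phosphinylacetate | COC(=O)CP(=O)(OCC(F)(F)F)OCC(F)(F)F | starting material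
33 | β,γ-unsaturated aldehyde (C14–CHO) | C[C@@H]1CN2C[C@H]3CC[C@H]4CCC=C4[C@@H](C=O)[C@@]3(CO[Si](C)(C)C(C)(C)C)C[C@]2(CO[Si](CC)(CC)CC)C15OCCO5 | intermediate
34 | Z-enoate with C19 triethylsilyl ether | C[C@@H]1CN2C[C@H]3CC[C@H]4CCC=C4[C@@H](/C=C\C(=O)OC)[C@@]3(CO[Si](C)(C)C(C)(C)C)C[C@]2(CO[Si](CC)(CC)CC)C15OCCO5 | intermediate
35 | Z-enoate primary alcohol | C[C@@H]1CN2C[C@H]3CC[C@H]4CCC=C4[C@@H](/C=C\C(=O)OC)[C@@]3(CO[Si](C)(C)C(C)(C)C)C[C@]2(CO)C15OCCO5 | intermediate
36 | tetracyclic Z-enoate with formyl group on C20 (key-step precursor) | C[C@@H]1CN2C[C@H]3CC[C@H]4CCC=C4[C@@H](/C=C\C(=O)OC)[C@@]3(CO[Si](C)(C)C(C)(C)C)C[C@]2(C=O)C15OCCO5 | intermediate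
37 | hydroxy Z-ester (ring F closed, C19–OH) | C[C@@H]1CN2C[C@H]3CC[C@H]4CCC=C4[C@@]4(/C=C\C(=O)OC)[C@H](O)[C@@]2(C[C@@]34CO[Si](C)(C)C(C)(C)C)C15OCCO5 | intermediate
38 | hexacyclic α,β-unsaturated lactone (key-step product) | C[C@@H]1CN2C[C@H]3CC[C@H]4CCC=C4[C@@]45C=CC(=O)O[C@@H]4[C@@]2(C[C@@]35CO[Si](C)(C)C(C)(C)C)C16OCCO6 | intermediate
39 | saturated lactone (ketal, silyl ether) | C[C@@H]1CN2C[C@H]3CC[C@H]4CCC=C4[C@@]45CCC(=O)O[C@@H]4[C@@]2(C[C@@]35CO[Si](C)(C)C(C)(C)C)C16OCCO6 | intermediate
40 | CNP0180795.1 | C[C@@H]1CN2C[C@H]3CC[C@H]4CCC=C4[C@@]45CCC(=O)O[C@@H]4[C@@]2(C[C@@]35CO)C1=O | target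

**Step count and risk**

Total: 27 steps. Longest linear sequence: 25 steps (steps 1–3 and 6–27); steps 4–5 make the aldehyde 10 on a side branch.

Three steps most likely to fail:

1. Step 25 (key step). Reprotonation of the crowded enolate at C12 or C16 could isomerise the enoate into conjugation, or the aldol equilibrium could lie on the open side, before the bond to the fully substituted γ carbon forms. Fallback: set out from 31. Buffered HF·pyridine removes the triethylsilyl group to give the diol F1. Dess–Martin oxidation of both primary alcohols gives the dialdehyde F2. Pyrrolidine/AcOH then promotes an intramolecular aldol addition in which the dienamine of the β,γ-unsaturated aldehyde attacks the C20 formyl group through C14 (5-exo), giving the cyclopentane hydroxy aldehyde F3. Still–Gennari olefination of F3 with 32 (KN(SiMe3)2, 18-crown-6, THF, −78 °C) gives the hydroxy Z-ester 37, which lactonises in the flask. The fallback comes back to the route at 38.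

2. Step 6 (aldol at C20). The aldehyde could approach the enolate of 7 from both faces (poor facial selectivity at C20), and the lithium aldolate could revert on warming. Fallback: set out from 7. CF3CO2H removes the carbamate to give the secondary amine F4. Aza-Michael addition to methacrylonitrile (MeOH, 60 °C) gives the N-(2-cyanopropyl) amine F5. LiN(SiMe3)2 deprotonates only the ester α-position, and the enolate adds to the nitrile through the nitrogen tether (Thorpe-type 5-exo-dig closure); the five-membered transition state tied to nitrogen restricts the approach to the face of C20 anti to the axial C22 substituent more tightly than the open aldol. This gives the cyclic imine F6, and aqueous acid hydrolyses it to the ketone, so the fallback comes back to the route at 14. C2 is then no longer taken from the chiral pool; it is α to the ketone and would be equilibrated with mild base before step 9.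

3. Step 3 (annulation). Base-induced loss of HBr from the bromo ester 6 could outrun N-alkylation by the weakly nucleophilic carbamate anion. Fallback: set out from 4. Michael addition to methyl acrylate (Cs2CO3 cat., MeCN) gives the diester F7. Trifluoroacetylation of its ester enolate (LiN(SiMe3)2, CF3CO2CH2CF3) gives the α-trifluoroacetyl ester F8 (not isolated), and MsN3/Et3N converts it by deacylative diazo transfer to the α-diazo ester F9. Rh2(OAc)4 (1 mol %, CH2Cl2, 25 °C) then closes ring B by intramolecular N–H insertion into the carbamate, and the fallback comes back to the route at 7.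

**Further compounds**

F1 | step 25 | diol (31 without the triethylsilyl group) | C[C@@H]1CN2C[C@H]3CC[C@H]4CCC=C4[C@@H](CO)[C@@]3(CO[Si](C)(C)C(C)(C)C)C[C@]2(CO)C15OCCO5
F2 | step 25 | dialdehyde (CHO on C14 and on C20) | C[C@@H]1CN2C[C@H]3CC[C@H]4CCC=C4[C@@H](C=O)[C@@]3(CO[Si](C)(C)C(C)(C)C)C[C@]2(C=O)C15OCCO5
F3 | step 25 | cyclopentane hydroxy aldehyde (ring F closed, CHO on C14) | C[C@@H]1CN2C[C@H]3CC[C@H]4CCC=C4[C@@]4(C=O)[C@H](O)[C@@]2(C[C@@]34CO[Si](C)(C)C(C)(C)C)C15OCCO5
F4 | step 6 | secondary amine (7 without the carbamate) | N1C[C@@H](C=C)C(C#N)(C(=O)OC)CC1C(=O)OC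
F5 | step 6 | N-(2-cyanopropyl) amine | N#CC(C)CN1C[C@@H](C=C)C(C#N)(C(=O)OC)CC1C(=O)OC
F6 | step 6 | cyclic imine (ring A closed, C25=NH) | CC1CN2C[C@@H](C=C)C(C#N)(C(=O)OC)C[C@]2(C(=O)OC)C1=N
F7 | step 3 | Michael adduct of 4 with methyl acrylate | CC(C)(C)OC(=O)NC[C@@H](C=C)C(C#N)(C(=O)OC)CCC(=O)OC
F8 | step 3 | α-trifluoroacetyl ester | CC(C)(C)OC(=O)NC[C@@H](C=C)C(C#N)(C(=O)OC)CC(C(=O)C(F)(F)F)C(=O)OC
F9 | step 3 | α-diazo ester | CC(C)(C)OC(=O)NC[C@@H](C=C)C(C#N)(C(=O)OC)CC(=[N+]=[N-])C(=O)OC
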